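**Plan**
1. Retrosynthesis: the bond from the ethene bridge to C8 of coumarin A is cut first (Heck). Then the pyranone ring of coumarin B is opened back to a phenol (lactone C–O, C3=C4, formyl C–C). Then the C2–aryl and C1–CH3 bonds of the cyclohexene are cut, and last the two ring bonds of a Diels–Alder adduct.
2. Enabling feature (cyclohexene numbering: C1 quaternary, C2 aryl-bearing, C3=C4 alkene, methyl on C4): if the bridge carbon on C1 is read as a carboxyl carbon, C1 and C2 are the α- and β-carbons of a cyclohexa-1,3-diene-1-carboxylate. That diene already holds the C3=C4 ring alkene and the C4 methyl, so C2 can take an aryl nucleophile and C1 a methyl electrophile.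
3. Forward: the cyclohexadiene ring is made first (isoprene + propiolic acid) and converted to a hindered aryl dienoate. Aryl and methyl are added in one operation, the ester carbon becomes a vinyl group, the pyranone ring of coumarin B is annulated onto the aryl group, and coumarin A is joined last.
4. Stereochemistry: C2 comes from the chiral diether on lithium, C1 from methylation of the enolate anti to the new aryl group, and the E alkene from syn insertion and syn β-hydride elimination in the Heck step.

Key step: step 5

Assumption: the (R,R) diether is taken to steer the aryl group to the C2 face that gives (1R,2R)-11; if the sense proves opposite, the (S,S) antipode is used with nothing else changed.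

Step 1
Reactants: 1 isoprene; 2 propiolic acid
Product: 3 4-methylcyclohexa-1,4-diene-1-carboxylic acid
Conditions: toluene, hydroquinone (cat.), 110 °C, sealed tube, argon; recrystallisation
Reagents that add atoms: none
Why: Thermal Diels–Alder cycloaddition of the 2-substituted diene with the acetylenic acid should favour the 1,4 ("para") orientation of methyl and carboxyl, and the minor 3-methyl isomer is removed on crystallisation.

Step 2
Reactants: 3 4-methylcyclohexa-1,4-diene-1-carboxylic acid
Product: 4 4-methylcyclohexa-1,3-diene-1-carboxylic acid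
Conditions: KOtBu, DMSO, rt, argon; then aq. HCl
Reagents that add atoms: none
Why: Base-mediated prototropic isomerisation, in which deprotonation of the doubly allylic C3–H of the carboxylate and reprotonation at C5 moves the isolated alkene into linear conjugation (the thermodynamic isomer), with oxygen excluded to prevent aromatisation.

Step 3
Reactants: 4 4-methylcyclohexa-1,3-diene-1-carboxylic acid; 5 2,6-di-tert-butyl-4-methoxyphenol
Product: 7 2,6-di-tert-butyl-4-methoxyphenyl 4-methylcyclohexa-1,3-diene-1-carboxylate, via mixed trifluoroacetic anhydride 6 (not isolated)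
Conditions: (CF3CO)2O, CH2Cl2, 0 °C → rt
Reagents that add atoms: none
Why: Mixed-anhydride esterification, in which the carboxylic–trifluoroacetic anhydride transfers its non-fluorinated acyl group to oxygen even of a di-ortho-tert-butyl phenol.

Step 4
Reactants: 8 1,3-dimethoxybenzene
Product: 9 (2,6-dimethoxyphenyl)lithium
Conditions: n-BuLi (hexanes), Et2O, 0 °C → rt; solvent exchanged for toluene, used directly
Reagents that add atoms: n-butyllithium, [Li]CCCC
Why: Directed ortho-metalation, in which both methoxy groups coordinate lithium and acidify the carbon between them, so deprotonation should occur only there.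

Step 5
Reactants: 7 2,6-di-tert-butyl-4-methoxyphenyl 4-methylcyclohexa-1,3-diene-1-carboxylate; 9 (2,6-dimethoxyphenyl)lithium
Product: 11 2,6-di-tert-butyl-4-methoxyphenyl (1R,2R)-2-(2,6-dimethoxyphenyl)-1,4-dimethylcyclohex-3-ene-1-carboxylate (aryl cis to the ester carbon), via lithium ester enolate 10 (not isolated)
Conditions: (R,R)-1,2-dimethoxy-1,2-diphenylethane, toluene, −78 °C; then MeI, DMPU, −78 → −40 °C
Reagents that add atoms: iodomethane, CI
Why: The diether-bound aryllithium coordinates the carbonyl oxygen of the s-cis dienoate and transfers its aryl group to C2, the β-carbon, to give lithium enolate 10, which MeI (DMPU being added only after the C–C bond is made) alkylates on carbon at C1; the closest known reaction is the chiral-ligand-mediated conjugate addition of aryllithiums to 2,6-di-tert-butyl-4-methoxyphenyl cycloalkenecarboxylates with alkylation of the enolate, here applied to a dienoate and a di-ortho-substituted aryllithium. No ring is closed. The C2 configuration is controlled by the chiral diether on lithium, which selects the enantioface of the C1=C2 bond. The C1 configuration is controlled by the new aryl group: allylic strain with the exocyclic enolate turns it pseudoaxial, so methyl enters from the opposite face and the carboxyl carbon ends cis to aryl. The step needs 1,4-addition over 1,2- and 1,6-addition, which the two tert-butyl groups beside the ester oxygen and the fully substituted, methyl-bearing C4 should secure, and methylation must be complete below about −40 °C so that the enolate does not fragment to a ketene and the aryloxide.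

Step 6
Reactants: 11 2,6-di-tert-butyl-4-methoxyphenyl (1R,2R)-2-(2,6-dimethoxyphenyl)-1,4-dimethylcyclohex-3-ene-1-carboxylate
Product: 12 [(1R,2S)-2-(2,6-dimethoxyphenyl)-1,4-dimethylcyclohex-3-en-1-yl]methanol
Conditions: LiAlH4, THF, reflux; then H2O, aq. NaOH
Reagents that add atoms: none
Why: Ester reduction by LiAlH4, in which the small hydride should still reach the carbonyl carbon that is closed to carbon nucleophiles and the aryloxide is a good leaving group, while alkene and aryl ethers are inert.

Step 7
Reactants: 12 [(1R,2S)-2-(2,6-dimethoxyphenyl)-1,4-dimethylcyclohex-3-en-1-yl]methanol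
Product: 13 (1R,2R)-2-(2,6-dimethoxyphenyl)-1,4-dimethylcyclohex-3-ene-1-carbaldehyde
Conditions: Dess–Martin periodinane, CH2Cl2, 0 °C → rt
Reagents that add atoms: none
Why: Dess–Martin oxidation of the neopentyl primary alcohol should stop at the aldehyde, which has no α-hydrogen and so cannot epimerise.

Step 8
Reactants: 13 (1R,2R)-2-(2,6-dimethoxyphenyl)-1,4-dimethylcyclohex-3-ene-1-carbaldehyde
Product: 14 2-[(1S,6S)-6-ethenyl-3,6-dimethylcyclohex-2-en-1-yl]-1,3-dimethoxybenzene
Conditions: Ph3PCH3Br, KOtBu, THF, 0 °C → rt
Reagents that add atoms: methyltriphenylphosphonium bromide, C[P+](c1ccccc1)(c1ccccc1)c1ccccc1.[Br-]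
Why: Wittig methylenation, for which the unstabilised ylide is reactive enough toward the α-quaternary, non-enolisable aldehyde.

Step 9
Reactants: 14 2-[(1S,6S)-6-ethenyl-3,6-dimethylcyclohex-2-en-1-yl]-1,3-dimethoxybenzene
Product: 15 2-[(1S,6S)-6-ethenyl-3,6-dimethylcyclohex-2-en-1-yl]-3-methoxyphenol
Conditions: NaSEt, DMF, 130 °C; then aq. HCl
Reagents that add atoms: none
Why: SN2 demethylation of an aryl methyl ether by ethanethiolate, in which the two methoxy groups exchange by rotation about the aryl–C bond so either cleavage gives the same phenol, and the phenoxide formed should protect the second methoxy group from cleavage.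

Step 10
Reactants: 15 2-[(1S,6S)-6-ethenyl-3,6-dimethylcyclohex-2-en-1-yl]-3-methoxyphenol
Product: 17 3-[(1S,6S)-6-ethenyl-3,6-dimethylcyclohex-2-en-1-yl]-2-hydroxy-4-methoxybenzaldehyde, via salicyl alcohol 16 (not isolated)
Conditions: MgCl2, Et3N, (CH2O)n, MeCN, reflux; then aq. HCl
Reagents that add atoms: paraformaldehyde (as formaldehyde), C=O
Why: Magnesium-mediated ortho-formylation (Casnati–Skattebøl), in which the magnesium phenoxide directs formaldehyde to the only free ortho position and a second formaldehyde oxidises the hydroxymethyl intermediate by Oppenauer-type hydride transfer.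

Step 11
Reactants: 17 3-[(1S,6S)-6-ethenyl-3,6-dimethylcyclohex-2-en-1-yl]-2-hydroxy-4-methoxybenzaldehyde
Product: 19 8-[(1S,6S)-6-ethenyl-3,6-dimethylcyclohex-2-en-1-yl]-7-methoxy-2H-chromen-2-one, via ethyl hydroxycinnamate 18 (not isolated)
Conditions: Ph3P=CHCO2Et, N,N-diethylaniline, reflux
Reagents that add atoms: ethyl (triphenylphosphoranylidene)acetate, CCOC(=O)C=P(c1ccccc1)(c1ccccc1)c1ccccc1
Why: Wittig olefination followed by thermal E-to-Z isomerisation and lactonisation of the o-hydroxycinnamate should close the pyranone ring of coumarin B, the isolated alkenes being inert.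

Step 12
Reactants: 20 7-hydroxy-2H-chromen-2-one (umbelliferone)
Product: 21 7-hydroxy-8-iodo-2H-chromen-2-one
Conditions: I2, KI, aq. NH3, rt
Reagents that add atoms: iodine, II
Why: Electrophilic aromatic iodination of the phenoxide, which should go to C8 because that position is flanked and activated by both ring oxygens.

Step 13
Reactants: 21 7-hydroxy-8-iodo-2H-chromen-2-one
Product: 22 8-iodo-7-methoxy-2H-chromen-2-one
Conditions: MeI, K2CO3, acetone, reflux
Reagents that add atoms: iodomethane, CI
Why: Williamson O-methylation of the phenol under conditions mild enough to leave the lactone closed.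

Step 14
Reactants: 19 8-[(1S,6S)-6-ethenyl-3,6-dimethylcyclohex-2-en-1-yl]-7-methoxy-2H-chromen-2-one; 22 8-iodo-7-methoxy-2H-chromen-2-one
Product: 23 7-methoxy-8-[(E)-2-[(1S,2S)-2-(7-methoxy-2-oxo-2H-chromen-8-yl)-1,4-dimethylcyclohex-3-en-1-yl]ethenyl]-2H-chromen-2-one
Conditions: Pd(OAc)2 (cat.), n-Bu4NCl, NaHCO3, DMF, 85 °C, degassed
Reagents that add atoms: none
Why: Mizoroki–Heck reaction under ligand-free phase-transfer conditions, in which the arylpalladium iodide should add to the terminal alkene with aryl on the CH2 carbon and syn β-hydride elimination, possible only toward the new benzylic carbon because C1 is quaternary, gives the E alkene while the more substituted ring and coumarin alkenes stay untouched.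

**Compound list**
1 | isoprene | CC(=C)C=C | starting material
2 | propiolic acid | C#CC(=O)O | starting material
3 | 4-methylcyclohexa-1,4-diene-1-carboxylic acid | CC1=CCC(C(=O)O)=CC1 | intermediate
4 | 4-methylcyclohexa-1,3-diene-1-carboxylic acid | CC1=CC=C(C(=O)O)CC1 | intermediate
5 | 2,6-di-tert-butyl-4-methoxyphenol | COc1cc(C(C)(C)C)c(O)c(C(C)(C)C)c1 | starting material
6 | 4-methylcyclohexa-1,3-diene-1-carboxylic trifluoroacetic anhydride | CC1=CC=C(C(=O)OC(=O)C(F)(F)F)CC1 | intermediate
7 | 2,6-di-tert-butyl-4-methoxyphenyl 4-methylcyclohexa-1,3-diene-1-carboxylate | COc1cc(C(C)(C)C)c(OC(=O)C2=CC=C(C)CC2)c(C(C)(C)C)c1 | intermediate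
8 | 1,3-dimethoxybenzene | COc1cccc(OC)c1 | starting material
9 | (2,6-dimethoxyphenyl)lithium | [Li]c1c(OC)cccc1OC | intermediate
10 | lithium enolate of the 1,4-adduct, (2R) at the aryl-bearing carbon: lithium (2,6-di-tert-butyl-4-methoxyphenoxy)[(2R)-2-(2,6-dimethoxyphenyl)-4-methylcyclohex-3-en-1-ylidene]methanolate | COc1cc(C(C)(C)C)c(OC(O[Li])=C2CCC(C)=C[C@@H]2c2c(OC)cccc2OC)c(C(C)(C)C)c1 | intermediate
11 | 2,6-di-tert-butyl-4-methoxyphenyl (1R,2R)-2-(2,6-dimethoxyphenyl)-1,4-dimethylcyclohex-3-ene-1-carboxylate | COc1cc(C(C)(C)C)c(OC(=O)[C@]2(C)CCC(C)=C[C@@H]2c2c(OC)cccc2OC)c(C(C)(C)C)c1 | intermediate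
12 | [(1R,2S)-2-(2,6-dimethoxyphenyl)-1,4-dimethylcyclohex-3-en-1-yl]methanol | OC[C@]1(C)CCC(C)=C[C@@H]1c1c(OC)cccc1OC | intermediate
13 | (1R,2R)-2-(2,6-dimethoxyphenyl)-1,4-dimethylcyclohex-3-ene-1-carbaldehyde | O=C[C@]1(C)CCC(C)=C[C@@H]1c1c(OC)cccc1OC | intermediate
14 | 2-[(1S,6S)-6-ethenyl-3,6-dimethylcyclohex-2-en-1-yl]-1,3-dimethoxybenzene | C=C[C@]1(C)CCC(C)=C[C@@H]1c1c(OC)cccc1OC | intermediate
15 | 2-[(1S,6S)-6-ethenyl-3,6-dimethylcyclohex-2-en-1-yl]-3-methoxyphenol | C=C[C@]1(C)CCC(C)=C[C@@H]1c1c(OC)cccc1O | intermediate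
16 | 2-[(1S,6S)-6-ethenyl-3,6-dimethylcyclohex-2-en-1-yl]-6-(hydroxymethyl)-3-methoxyphenol | C=C[C@]1(C)CCC(C)=C[C@@H]1c1c(OC)ccc(CO)c1O | intermediate
17 | 3-[(1S,6S)-6-ethenyl-3,6-dimethylcyclohex-2-en-1-yl]-2-hydroxy-4-methoxybenzaldehyde | C=C[C@]1(C)CCC(C)=C[C@@H]1c1c(OC)ccc(C=O)c1O | intermediate
18 | ethyl (2E)-3-{3-[(1S,6S)-6-ethenyl-3,6-dimethylcyclohex-2-en-1-yl]-2-hydroxy-4-methoxyphenyl}prop-2-enoate (isomerises to Z before ring closure) | C=C[C@]1(C)CCC(C)=C[C@@H]1c1c(OC)ccc(/C=C/C(=O)OCC)c1O | intermediate
19 | 8-[(1S,6S)-6-ethenyl-3,6-dimethylcyclohex-2-en-1-yl]-7-methoxy-2H-chromen-2-one | C=C[C@]1(C)CCC(C)=C[C@@H]1c1c(OC)ccc2ccc(=O)oc12 | intermediate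
20 | 7-hydroxy-2H-chromen-2-one (umbelliferone) | O=c1ccc2ccc(O)cc2o1 | starting material
21 | 7-hydroxy-8-iodo-2H-chromen-2-one | O=c1ccc2ccc(O)c(I)c2o1 | intermediate
22 | 8-iodo-7-methoxy-2H-chromen-2-one | COc1ccc2ccc(=O)oc2c1I | intermediate
23 | 7-methoxy-8-[(E)-2-[(1S,2S)-2-(7-methoxy-2-oxo-2H-chromen-8-yl)-1,4-dimethylcyclohex-3-en-1-yl]ethenyl]-2H-chromen-2-one | COc1ccc2ccc(=O)oc2c1/C=C/[C@]1(C)CCC(C)=C[C@@H]1c1c(OC)ccc2ccc(=O)oc12 | target

**Step count:** 14 steps in total. The longest linear sequence is 11 steps (1, 2, 3, 5, 6, 7, 8, 9, 10, 11, 14).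

**Steps most likely to fail**

Step 5. The internally chelated, di-ortho-substituted aryllithium may bind the diether only weakly and add slowly. Face selection at C2 would then fall, and deprotonation of the dienoate at C5 or fragmentation of the enolate to a ketene could compete. The fallback sets out from 9 and rejoins the route at 13, so steps 5 to 7 are not needed. Compound 9 is formylated with DMF to 2,6-dimethoxybenzaldehyde F1. F1 is condensed with acetone (aqueous NaOH, Claisen–Schmidt) to (E)-4-(2,6-dimethoxyphenyl)but-3-en-2-one F2. F2 is methylenated (Ph3PCH3Br, KOtBu) to 1,3-dimethoxy-2-[(1E)-3-methylbuta-1,3-dien-1-yl]benzene F3. A catalytic enantioselective Diels–Alder reaction of F3 with methacrolein should then give 13 in one step, promoted by the oxazaborolidinium salt made from α,α-diphenylprolinol, o-tolylboroxine and HNTf2 (the enantiomer that leads to 13). The 1-aryl and 3-methyl groups of the diene both direct the formyl-bearing carbon next to the aryl carbon, the endo transition state should place formyl cis to aryl, and the catalyst fixes the absolute sense.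

Step 6. Hydride may fail to reach a carbonyl carbon screened by the quaternary C1 and by two tert-butyl groups, and forcing conditions could erode the material. The fallback sets out from 4 and rejoins at 13. It replaces the hindered ester by an aldimine as activating group, so neither reduction of a hindered ester nor reoxidation is required. Acid 4 is reduced (LiAlH4, Et2O, 0 °C) to (4-methylcyclohexa-1,3-dien-1-yl)methanol F4. F4 is oxidised (MnO2, CH2Cl2) to 4-methylcyclohexa-1,3-diene-1-carbaldehyde F5. F5 is condensed with cyclohexylamine (MgSO4) to (E)-N-cyclohexyl-1-(4-methylcyclohexa-1,3-dien-1-yl)methanimine F6. Conjugate addition of 9 to F6 under the same diether ligand in toluene at −78 °C should give the lithium azaenolate F7. F7 is methylated on carbon with MeI to (E)-N-cyclohexyl-1-[(1R,2S)-2-(2,6-dimethoxyphenyl)-1,4-dimethylcyclohex-3-en-1-yl]methanimine F8. Aqueous oxalic acid then hydrolyses F8 to 13.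

Step 14. Insertion of the di-ortho-substituted arylpalladium iodide into an alkene that sits on a quaternary carbon may stall, and reductive loss of iodine from 22 would then take over. The fallback sets out from 19 and rejoins at 23. Cross-metathesis of 19 with vinylboronic acid pinacol ester (second-generation Hoveyda–Grubbs catalyst, CH2Cl2, 40 °C) should give 7-methoxy-8-[(1S,6S)-3,6-dimethyl-6-[(E)-2-(4,4,5,5-tetramethyl-1,3,2-dioxaborolan-2-yl)ethenyl]cyclohex-2-en-1-yl]-2H-chromen-2-one F9. Suzuki–Miyaura coupling of F9 with 22 (Pd(OAc)2, SPhos, K3PO4, toluene–water, 60 °C) then forms the same bond with the alkene geometry already set.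

**Further compounds**
F1 | step 5 | 2,6-dimethoxybenzaldehyde | COc1cccc(OC)c1C=O
F2 | step 5 | (E)-4-(2,6-dimethoxyphenyl)but-3-en-2-one | COc1cccc(OC)c1/C=C/C(C)=O
F3 | step 5 | 1,3-dimethoxy-2-[(1E)-3-methylbuta-1,3-dien-1-yl]benzene | COc1cccc(OC)c1/C=C/C(C)=C
F4 | step 6 | (4-methylcyclohexa-1,3-dien-1-yl)methanol | CC1=CC=C(CO)CC1
F5 | step 6 | 4-methylcyclohexa-1,3-diene-1-carbaldehyde | CC1=CC=C(C=O)CC1
F6 | step 6 | (E)-N-cyclohexyl-1-(4-methylcyclohexa-1,3-dien-1-yl)methanimine | CC1=CC=C(/C=N/C2CCCCC2)CC1
F7 | step 6 | lithium cyclohexyl{[(2S)-2-(2,6-dimethoxyphenyl)-4-methylcyclohex-3-en-1-ylidene]methyl}azanide (lithium azaenolate) | [Li]N(C1CCCCC1)C=C1CCC(C)=C[C@@H]1c1c(OC)cccc1OC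
F8 | step 6 | (E)-N-cyclohexyl-1-[(1R,2S)-2-(2,6-dimethoxyphenyl)-1,4-dimethylcyclohex-3-en-1-yl]methanimine | C1CCCCC1/N=C/[C@]1(C)CCC(C)=C[C@@H]1c1c(OC)cccc1OC
F9 | step 14 | 7-methoxy-8-[(1S,6S)-3,6-dimethyl-6-[(E)-2-(4,4,5,5-tetramethyl-1,3,2-dioxaborolan-2-yl)ethenyl]cyclohex-2-en-1-yl]-2H-chromen-2-one | CC1(C)OB(/C=C/[C@]2(C)CCC(C)=C[C@@H]2c2c(OC)ccc3ccc(=O)oc23)OC1(C)C
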